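A direct plan would keep the C5–C10 bond until the end (ring atoms C1–C10; C18O2H on C4, C17O2H on C8, C19H2= on C5, C20H3 and the C11H2–C12(=O)–furyl chain on C9). It would build the trans-fused hexahydronaphthalene A1 by Diels–Alder reaction of a 1-vinylcyclohexene such as A2 with methyl propiolate, open A1 with light (6π) to the E,Z,E-triene A3, and let a thermal [1,7]-hydrogen shift finish the ring. Its weakest steps would be:
- the cycloaddition that closes the second ring: a tetrasubstituted diene beside a quaternary carbon would need forcing conditions, with uncertain regio- and facial selectivity and a base isomerisation to reach the trans fusion;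
- the photochemical ring opening: a photostationary mixture, low conversion, and a furyl ketone that also absorbs;
- the addition of 3-furyllithium to a dicarboxylate: large excess, poor solubility, over-addition.

The route inserts C2–C3 between C1 and C4 instead of cutting a decalin. The cross-conjugated unit C19=C5–C4(CO2R)=C3–C2=C1 of the ten-membered ring is the retron of a cyclobutene fused to an eight-membered ring (bicyclo[6.2.0]dec-9-ene 21). Thermal 4π electrocyclic opening of its C1–C4 bond gives the ten-membered ring and the diene in one operation, as a ring expansion, and destroys the two cyclobutene stereocentres, so every cycloadduct isomer converges. The eight-membered ring comes from a cyclohexanone by an analogous two-carbon expansion. No Diels–Alder of a hindered diene, no photochemical step and no aryllithium addition remain; C8 and C9 are fixed early and never touched again.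

Key step: step 11

Assumption: phenyl vinyl selenide (15) is taken as purchasable (otherwise one step from PhSeBr and vinylmagnesium bromide), and the enantiomer of the Diels–Alder catalyst in step 2 is the one that gives (1R)-4.

Step 1
Reactants: 1 (3E)-pent-3-en-2-one
Product: 2 (3E)-2-[tri(propan-2-yl)silyloxy]penta-1,3-diene
Conditions: TIPSOTf (1.05 equiv), Et3N (1.3 equiv), Et2O, 0 °C
Reagents that add atoms: triisopropylsilyl trifluoromethanesulfonate CC(C)[Si](OS(=O)(=O)C(F)(F)F)(C(C)C)C(C)C
Why: Soft enolisation (silyl triflate/amine) of the methyl ketone at CH3 gives the cross-conjugated 2-silyloxy diene with the E-propenyl unit intact (silyl enol ether formation); no stereocentre is involved.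

Step 2
Reactants: 2 (3E)-2-[tri(propan-2-yl)silyloxy]penta-1,3-diene; 3 2,2,2-trifluoroethyl prop-2-enoate
Product: 4 2,2,2-trifluoroethyl (1R,2S)-2-methyl-4-[tri(propan-2-yl)silyloxy]cyclohex-3-ene-1-carboxylate
Conditions: o-tolyl-oxazaborolidine from α,α-diphenylprolinol protonated with Tf2NH (cationic oxazaborolidinium triflimide, 15 mol %), CH2Cl2, −78 °C
Reagents that add atoms: none
Why: Catalytic enantioselective Diels–Alder reaction: the 2-silyloxy and 1-methyl groups both direct the ester carbon (C8) next to the methyl-bearing carbon and "para" to the silyloxy carbon (C5), the chiral cationic Lewis acid bound to the acrylate shields one face so that C8 should be set as R, and the cis (endo) methyl stereocentre at C9 is expendable because it is planarised in step 4.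

Step 3
Reactants: 5 S-ethyl ethanethioate
Product: 6 tert-butyl{[1-(ethylsulfanyl)ethenyl]oxy}dimethylsilane
Conditions: TBSOTf (1.05 equiv), Et3N (1.2 equiv), CH2Cl2, 0 °C
Reagents that add atoms: tert-butyldimethylsilyl trifluoromethanesulfonate CC(C)(C)[Si](C)(C)OS(=O)(=O)C(F)(F)F
Why: Soft enolisation of the thioester gives the ketene silyl thioacetal, a strong π-nucleophile that carries C11 and C12 at the oxidation level needed for the later ketone synthesis.

Step 4
Reactants: 4 2,2,2-trifluoroethyl (1R,2S)-2-methyl-4-[tri(propan-2-yl)silyloxy]cyclohex-3-ene-1-carboxylate; 6 tert-butyl{[1-(ethylsulfanyl)ethenyl]oxy}dimethylsilane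
Product: 8 2,2,2-trifluoroethyl (1R,2R)-4-[tert-butyl(dimethyl)silyloxy]-2-[2-(ethylsulfanyl)-2-oxoethyl]-2-methylcyclohex-3-ene-1-carboxylate, via enone 7 (not isolated)
Conditions: Pd(OAc)2 (1.1 equiv), MeCN, 23 °C; filter (Celite), evaporate with PhMe below 25 °C; 6 (1.5 equiv), Tf2NH (5 mol %), CH2Cl2, −78 °C; Et3N quench
Reagents that add atoms: none
Why: Saegusa–Ito oxidation (palladium enolate at C10, β-hydride loss from C9) gives enone 7, which is used without base or chromatography because C8–H is vinylogously acidic, and silyl-triflimide-catalysed Mukaiyama–Michael addition of 6 then forms the quaternary C9 with the nucleophile entering anti to the C8 ester (held pseudoaxial by allylic strain with the C9 methyl), so that C11 should be trans and CH3 cis to C17, while silyl transfer leaves the enol ether regiodefined at C5=C10.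

Step 5
Reactants: 8 2,2,2-trifluoroethyl (1R,2R)-4-[tert-butyl(dimethyl)silyloxy]-2-[2-(ethylsulfanyl)-2-oxoethyl]-2-methylcyclohex-3-ene-1-carboxylate; 9 methyl prop-2-ynoate
Product: 11 1-methyl 5-(2,2,2-trifluoroethyl) (5R,6R,7Z)-6-[2-(ethylsulfanyl)-2-oxoethyl]-6-methyl-2-oxocyclooct-7-ene-1,5-dicarboxylate (C1 epimers/enol form), via cyclobutene silyl ether 10 (not isolated)
Conditions: 9 (1.5 equiv), Tf2NH (5 mol %), CH2Cl2, −78 → −40 °C; Et3N, evaporate; TBAF/AcOH (1:1, 1.2 equiv), THF, 0 → 23 °C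
Reagents that add atoms: none
Why: Acid (silyl triflimide)-catalysed stepwise [2+2] cycloaddition of the silyl enol ether with the propiolate (C10 attacks the alkyne terminus, the ester-bearing carbon closes on C5) followed by fluoride-triggered retro-aldol fragmentation of the strained cyclobutenol across C5–C10 (vinylogous ester enolate as leaving group) is a two-carbon ring expansion that inserts C1 and C4 and leaves C8 and C9 untouched.

Step 6
Reactants: 11 1-methyl 5-(2,2,2-trifluoroethyl) (5R,6R,7Z)-6-[2-(ethylsulfanyl)-2-oxoethyl]-6-methyl-2-oxocyclooct-7-ene-1,5-dicarboxylate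
Product: 12 1-methyl 5-(2,2,2-trifluoroethyl) (5R,6S)-6-[2-(ethylsulfanyl)-2-oxoethyl]-6-methyl-2-oxocyclooctane-1,5-dicarboxylate (C1 epimers/enol form)
Conditions: 2-nitrobenzenesulfonohydrazide (4 equiv), Et3N, CH2Cl2, 23 °C
Reagents that add atoms: none
Why: Diimide reduction (concerted syn transfer of two hydrogens) should saturate the ring-cis C1=C10 bond but not the hydrogen-bonded, tetrasubstituted enol double bond, and is chosen over catalytic hydrogenation because of the thioester.

Step 7
Reactants: 12 1-methyl 5-(2,2,2-trifluoroethyl) (5R,6S)-6-[2-(ethylsulfanyl)-2-oxoethyl]-6-methyl-2-oxocyclooctane-1,5-dicarboxylate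
Product: 14 1-methyl 5-(2,2,2-trifluoroethyl) (1E,4S,5R)-4-[2-(ethylsulfanyl)-2-oxoethyl]-4-methyl-8-oxocyclooct-1-ene-1,5-dicarboxylate (ring-cis double bond), via α-phenylselanyl keto ester 13 (not isolated)
Conditions: PhSeCl (1.1 equiv), pyridine (1.2 equiv), CH2Cl2, 0 °C; 30 % H2O2, 0 → 23 °C
Reagents that add atoms: none
Why: α-Selenenylation of the enolised β-keto ester and selenoxide syn-elimination, which can take a hydrogen only from C1, gives the alkylidene β-keto ester with the C4=C1 double bond; it is used at once to avoid tautomerisation to the dienol.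

Step 8
Reactants: 14 1-methyl 5-(2,2,2-trifluoroethyl) (1E,4S,5R)-4-[2-(ethylsulfanyl)-2-oxoethyl]-4-methyl-8-oxocyclooct-1-ene-1,5-dicarboxylate; 15 (ethenylselanyl)benzene
Product: 18 1-methyl 5-(2,2,2-trifluoroethyl) (5R,6S)-6-[2-(ethylsulfanyl)-2-oxoethyl]-6-methyl-2-oxobicyclo[6.2.0]dec-9-ene-1,5-dicarboxylate (ring-fusion isomers at C1 and C8), via cyclobutyl selenide 16 (not isolated), via selenoxide 17 (not isolated)
Conditions: 15 (2 equiv), EtAlCl2 (1.1 equiv), CH2Cl2, −78 °C; aq. Rochelle salt, extract; crude in CH2Cl2, pyridine (2 equiv), 30 % H2O2, 0 → 30 °C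
Reagents that add atoms: none
Why: Lewis-acid-promoted stepwise [2+2] cycloaddition (Michael addition of the vinyl selenide CH2 terminus to C1 of the chelated alkylidene β-keto ester, then closure of the C4 enolate on the selenium-stabilised cation) followed by selenoxide syn-elimination, possible only toward C2 because C4 is quaternary, gives the fused cyclobutene; the configurations at C1 and C4 (cis fusion expected) are irrelevant because step 11 destroys them.

Step 9
Reactants: 18 1-methyl 5-(2,2,2-trifluoroethyl) (5R,6S)-6-[2-(ethylsulfanyl)-2-oxoethyl]-6-methyl-2-oxobicyclo[6.2.0]dec-9-ene-1,5-dicarboxylate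
Product: 19 1-methyl 5-(2,2,2-trifluoroethyl) (5R,6S)-6-[2-(ethylsulfanyl)-2-oxoethyl]-6-methyl-2-methylidenebicyclo[6.2.0]dec-9-ene-1,5-dicarboxylate
Conditions: Zn dust, CH2Br2, TiCl4 (reagent preformed in THF), CH2Cl2, 0 → 23 °C
Reagents that add atoms: dibromomethane BrCBr
Why: Lombardo methylenation is non-basic and ketone-selective, so the hindered C5 ketone beside the quaternary C4 should be converted into the C19 methylidene without touching the esters, the thioester or the cyclobutene.

Step 10
Reactants: 19 1-methyl 5-(2,2,2-trifluoroethyl) (5R,6S)-6-[2-(ethylsulfanyl)-2-oxoethyl]-6-methyl-2-methylidenebicyclo[6.2.0]dec-9-ene-1,5-dicarboxylate; 20 furan-3-ylboronic acid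
Product: 21 1-methyl 5-(2,2,2-trifluoroethyl) (5R,6S)-6-[2-(furan-3-yl)-2-oxoethyl]-6-methyl-2-methylidenebicyclo[6.2.0]dec-9-ene-1,5-dicarboxylate
Conditions: 20 (1.5 equiv), Pd2(dba)3 (2.5 mol %), tri(2-furyl)phosphine (15 mol %), Cu(O2CC4H3S) (copper thiophene-2-carboxylate, 1.6 equiv), THF, 45 °C
Reagents that add atoms: none
Why: Liebeskind–Srogl coupling converts the thioester into the 3-furyl ketone under neutral conditions (oxidative addition of zerovalent palladium into the C–S bond, copper-carboxylate-assisted transmetalation from boron), leaving both esters alone and staying well below the temperature of cyclobutene opening.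

Step 11
Reactants: 21 1-methyl 5-(2,2,2-trifluoroethyl) (5R,6S)-6-[2-(furan-3-yl)-2-oxoethyl]-6-methyl-2-methylidenebicyclo[6.2.0]dec-9-ene-1,5-dicarboxylate
Product: 23 7-methyl 1-(2,2,2-trifluoroethyl) (1R,2S,4Z,6E)-2-[2-(furan-3-yl)-2-oxoethyl]-2-methyl-8-methylidenecyclodeca-4,6-diene-1,7-dicarboxylate, via ring-trans diene isomer 22 (not isolated)
Conditions: PhMe (0.01 M, degassed, 1 mol % BHT), 95 °C, dark; cool; I2 (2 mol %), CH2Cl2, daylight lamp, 23 °C; aq. Na2S2O3
Reagents that add atoms: none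
Why: Thermal conrotatory 4π electrocyclic ring opening of the cyclobutene breaks the C1–C4 σ bond (weakened by the C18 ester and the C5=C19 alkenyl group on C4) and turns the bicyclo[6.2.0]decene into the ten-membered ring with the C1=C2–C3=C4 diene cross-conjugated to the methylidene; the closest known reaction is the opening of cis-bicyclo[6.2.0]dec-9-ene to cis,trans-cyclodeca-1,3-diene. No ring is closed: the step is a ring expansion (8 + 2 → 10) by cleavage of the zero bridge, so the entropic and transannular cost of a medium-ring closure never arises. No stereocentre is formed, C8 and C9 are untouched, and the two cyclobutene stereocentres (C1, C4) are destroyed, so all ring-fusion and facial isomers of 21 converge. The step needs ring-cis geometry at both new double bonds: a cis-fused cyclobutene must open with one ring bond turning inward and one outward (the C10 alkyl group outward, as torquoselectivity dictates), which should give the strained ring-trans C1=C2 isomer 22, and reversible iodine-atom addition to the dienoate should then equilibrate it to the all-ring-cis diene 23 (cis,cis-cyclodeca-1,3-dienes being the stable isomers), while any trans-fused cyclobutene gives 23 directly. The temperature is kept below 100 °C because the product equilibrates by [1,7]-hydrogen shift with an E,Z,E-triene that could cyclise irreversibly at higher temperature.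

Step 12
Reactants: 23 7-methyl 1-(2,2,2-trifluoroethyl) (1R,2S,4Z,6E)-2-[2-(furan-3-yl)-2-oxoethyl]-2-methyl-8-methylidenecyclodeca-4,6-diene-1,7-dicarboxylate
Product: 25 (1R,2S,4Z,6E)-2-[2-(furan-3-yl)-2-oxoethyl]-2-methyl-8-methylidenecyclodeca-4,6-diene-1,7-dicarboxylic acid, via dilithium dicarboxylate 24 (not isolated)
Conditions: LiOH·H2O (6 equiv), THF/H2O (3:1), 0 → 35 °C; 1 M HCl to pH 3, extract
Reagents that add atoms: lithium hydroxide [Li+].[OH-]
Why: Saponification (BAc2): the activated trifluoroethyl ester at the hindered C17 and the conjugated methyl ester at C18 should both be hydrolysed by LiOH under mild conditions, the carboxylates protect C8 against epimerisation, and acidification gives the diacid.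

Compound list
1 | (3E)-pent-3-en-2-one | C/C=C/C(C)=O | starting material
2 | (3E)-2-[tri(propan-2-yl)silyloxy]penta-1,3-diene | C/C=C/C(=C)O[Si](C(C)C)(C(C)C)C(C)C | intermediate
3 | 2,2,2-trifluoroethyl prop-2-enoate | C=CC(=O)OCC(F)(F)F | starting material
4 | 2,2,2-trifluoroethyl (1R,2S)-2-methyl-4-[tri(propan-2-yl)silyloxy]cyclohex-3-ene-1-carboxylate | CC(C)[Si](C(C)C)(C(C)C)OC1=C[C@H](C)[C@H](C(=O)OCC(F)(F)F)CC1 | intermediate
5 | S-ethyl ethanethioate | CCSC(C)=O | starting material
6 | tert-butyl{[1-(ethylsulfanyl)ethenyl]oxy}dimethylsilane | C=C(SCC)O[Si](C)(C)C(C)(C)C | intermediate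
7 | 2,2,2-trifluoroethyl (1R)-2-methyl-4-oxocyclohex-2-ene-1-carboxylate | O=C1CC[C@@H](C(=O)OCC(F)(F)F)C(C)=C1 | intermediate
8 | 2,2,2-trifluoroethyl (1R,2R)-4-[tert-butyl(dimethyl)silyloxy]-2-[2-(ethylsulfanyl)-2-oxoethyl]-2-methylcyclohex-3-ene-1-carboxylate | CC(C)(C)[Si](C)(C)OC1=C[C@@](C)(CC(=O)SCC)[C@H](C(=O)OCC(F)(F)F)CC1 | intermediate
9 | methyl prop-2-ynoate | C#CC(=O)OC | starting material
10 | 7-methyl 3-(2,2,2-trifluoroethyl) (2R,3R)-6-[tert-butyl(dimethyl)silyloxy]-2-[2-(ethylsulfanyl)-2-oxoethyl]-2-methylbicyclo[4.2.0]oct-7-ene-3,7-dicarboxylate (cis-fused; bridgeheads not assigned) | COC(=O)C1=CC2[C@@](C)(CC(=O)SCC)[C@H](C(=O)OCC(F)(F)F)CCC21O[Si](C)(C)C(C)(C)C | intermediate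
11 | 1-methyl 5-(2,2,2-trifluoroethyl) (5R,6R,7Z)-6-[2-(ethylsulfanyl)-2-oxoethyl]-6-methyl-2-oxocyclooct-7-ene-1,5-dicarboxylate (C1 epimers, enol form) | O=C1CC[C@@H](C(=O)OCC(F)(F)F)[C@](C)(CC(=O)SCC)/C=C\C1C(=O)OC | intermediate
12 | 1-methyl 5-(2,2,2-trifluoroethyl) (5R,6S)-6-[2-(ethylsulfanyl)-2-oxoethyl]-6-methyl-2-oxocyclooctane-1,5-dicarboxylate (C1 epimers, enol form) | O=C1CC[C@@H](C(=O)OCC(F)(F)F)[C@](C)(CC(=O)SCC)CCC1C(=O)OC | intermediate
13 | 1-methyl 5-(2,2,2-trifluoroethyl) (5R,6S)-6-[2-(ethylsulfanyl)-2-oxoethyl]-6-methyl-2-oxo-1-(phenylselanyl)cyclooctane-1,5-dicarboxylate (C1 not assigned) | O=C1CC[C@@H](C(=O)OCC(F)(F)F)[C@](C)(CC(=O)SCC)CCC1([Se]c1ccccc1)C(=O)OC | intermediate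
14 | 1-methyl 5-(2,2,2-trifluoroethyl) (1E,4S,5R)-4-[2-(ethylsulfanyl)-2-oxoethyl]-4-methyl-8-oxocyclooct-1-ene-1,5-dicarboxylate | O=C1CC[C@@H](C(=O)OCC(F)(F)F)[C@](C)(CC(=O)SCC)C/C=C\1C(=O)OC | intermediate
15 | (ethenylselanyl)benzene (phenyl vinyl selenide) | C=C[Se]c1ccccc1 | starting material
16 | 1-methyl 5-(2,2,2-trifluoroethyl) (5R,6S)-6-[2-(ethylsulfanyl)-2-oxoethyl]-6-methyl-2-oxo-10-(phenylselanyl)bicyclo[6.2.0]decane-1,5-dicarboxylate (C1, C8, C10 not assigned) | O=C1CC[C@@H](C(=O)OCC(F)(F)F)[C@](C)(CC(=O)SCC)CC2CC([Se]c3ccccc3)C12C(=O)OC | intermediate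
17 | 1-methyl 5-(2,2,2-trifluoroethyl) (5R,6S)-10-(benzeneseleninyl)-6-[2-(ethylsulfanyl)-2-oxoethyl]-6-methyl-2-oxobicyclo[6.2.0]decane-1,5-dicarboxylate (C1, C8, C10, Se not assigned) | O=C1CC[C@@H](C(=O)OCC(F)(F)F)[C@](C)(CC(=O)SCC)CC2CC([Se](=O)c3ccccc3)C12C(=O)OC | intermediate
18 | 1-methyl 5-(2,2,2-trifluoroethyl) (5R,6S)-6-[2-(ethylsulfanyl)-2-oxoethyl]-6-methyl-2-oxobicyclo[6.2.0]dec-9-ene-1,5-dicarboxylate (C1, C8 not assigned) | O=C1CC[C@@H](C(=O)OCC(F)(F)F)[C@](C)(CC(=O)SCC)CC2C=CC12C(=O)OC | intermediate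
19 | 1-methyl 5-(2,2,2-trifluoroethyl) (5R,6S)-6-[2-(ethylsulfanyl)-2-oxoethyl]-6-methyl-2-methylidenebicyclo[6.2.0]dec-9-ene-1,5-dicarboxylate (C1, C8 not assigned) | C=C1CC[C@@H](C(=O)OCC(F)(F)F)[C@](C)(CC(=O)SCC)CC2C=CC12C(=O)OC | intermediate
20 | furan-3-ylboronic acid | OB(O)c1ccoc1 | starting material
21 | 1-methyl 5-(2,2,2-trifluoroethyl) (5R,6S)-6-[2-(furan-3-yl)-2-oxoethyl]-6-methyl-2-methylidenebicyclo[6.2.0]dec-9-ene-1,5-dicarboxylate (C1, C8 not assigned) | C=C1CC[C@@H](C(=O)OCC(F)(F)F)[C@](C)(CC(=O)c3ccoc3)CC2C=CC12C(=O)OC | intermediate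
22 | 7-methyl 1-(2,2,2-trifluoroethyl) (1R,2S,4E,6E)-2-[2-(furan-3-yl)-2-oxoethyl]-2-methyl-8-methylidenecyclodeca-4,6-diene-1,7-dicarboxylate (C4=C5 ring-trans) | C=C1CC[C@@H](C(=O)OCC(F)(F)F)[C@](C)(CC(=O)c2ccoc2)C/C=C/C=C\1C(=O)OC | intermediate
23 | 7-methyl 1-(2,2,2-trifluoroethyl) (1R,2S,4Z,6E)-2-[2-(furan-3-yl)-2-oxoethyl]-2-methyl-8-methylidenecyclodeca-4,6-diene-1,7-dicarboxylate | C=C1CC[C@@H](C(=O)OCC(F)(F)F)[C@](C)(CC(=O)c2ccoc2)C/C=C\C=C/1C(=O)OC | intermediate
24 | dilithium (1R,2S,4Z,6E)-2-[2-(furan-3-yl)-2-oxoethyl]-2-methyl-8-methylidenecyclodeca-4,6-diene-1,7-dicarboxylate | [Li+].[Li+].C=C1CC[C@@H](C(=O)[O-])[C@](C)(CC(=O)c2ccoc2)C/C=C\C=C/1C(=O)[O-] | intermediate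
25 | (1R,2S,4Z,6E)-2-[2-(furan-3-yl)-2-oxoethyl]-2-methyl-8-methylidenecyclodeca-4,6-diene-1,7-dicarboxylic acid | C=C1CC[C@@H](C(=O)O)[C@](C)(CC(=O)c2ccoc2)C/C=C\C=C/1C(=O)O | target

Total step count: 12. Longest linear sequence: 11 steps (1, 2, 4–12); step 3 is a one-step branch.

Steps most likely to fail

1. Step 11. The ring opening may need a temperature at which the triene, after [1,7]-hydrogen shift, cyclises irreversibly, or the iodine-mediated equilibration may not stop at the ring geometry. The fallback sets out from 18, whose acyl group on C4 should lower the barrier. Heating 18 (PhMe, about 70 °C) and then cat. I2 would give the ten-membered dienone 7-methyl 1-(2,2,2-trifluoroethyl) (1R,2S,4Z,6E)-2-[2-(ethylsulfanyl)-2-oxoethyl]-2-methyl-8-oxocyclodeca-4,6-diene-1,7-dicarboxylate F1, which has no methylidene and therefore no [1,7] pathway. Methylenation with Zn/CH2Br2/TiCl4 would give the triene thioester 7-methyl 1-(2,2,2-trifluoroethyl) (1R,2S,4Z,6E)-2-[2-(ethylsulfanyl)-2-oxoethyl]-2-methyl-8-methylidenecyclodeca-4,6-diene-1,7-dicarboxylate F2, and the coupling of step 10 with 20 comes back to the route at 23.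

2. Step 8. The zwitterion from the Michael addition may close on oxygen (dihydropyran) or revert, and the selenoxide may eliminate slowly toward a strained cyclobutene. The fallback sets out from 14: irradiation (Pyrex filter) with excess (E)-1,2-dichloroethene would give the photocycloadduct 1-methyl 5-(2,2,2-trifluoroethyl) (5R,6S)-9,10-dichloro-6-[2-(ethylsulfanyl)-2-oxoethyl]-6-methyl-2-oxobicyclo[6.2.0]decane-1,5-dicarboxylate F3, and reductive elimination with zinc dust (AcOH/Et2O) comes back to the route at 18.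

3. Step 4. Enone 7 may enolise toward C8 during the oxidation and lose enantiomeric purity, and the ketene acetal may add 1,2 to the hindered enone. The fallback sets out from 3 and never forms a free enone. Pentane-2,4-dione with TBSOTf/Et3N would give (3Z)-2,4-bis[tert-butyl(dimethyl)silyloxy]penta-1,3-diene F4. Its cycloaddition with 3 under the conditions of step 2 would give 2,2,2-trifluoroethyl (1R)-2,4-bis[tert-butyl(dimethyl)silyloxy]-2-methylcyclohex-3-ene-1-carboxylate F5, in which C9 carries methyl and silyloxy. Tf2NH-catalysed ionisation of this tertiary allylic silyl ether in the presence of 6 (CH2Cl2, −78 °C) would let the ketene acetal add anti to the C8 ester and comes back to the route at 8.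

Further compounds
F1 | step 11 | 7-methyl 1-(2,2,2-trifluoroethyl) (1R,2S,4Z,6E)-2-[2-(ethylsulfanyl)-2-oxoethyl]-2-methyl-8-oxocyclodeca-4,6-diene-1,7-dicarboxylate | O=C1CC[C@@H](C(=O)OCC(F)(F)F)[C@](C)(CC(=O)SCC)C/C=C\C=C/1C(=O)OC
F2 | step 11 | 7-methyl 1-(2,2,2-trifluoroethyl) (1R,2S,4Z,6E)-2-[2-(ethylsulfanyl)-2-oxoethyl]-2-methyl-8-methylidenecyclodeca-4,6-diene-1,7-dicarboxylate | C=C1CC[C@@H](C(=O)OCC(F)(F)F)[C@](C)(CC(=O)SCC)C/C=C\C=C/1C(=O)OC
F3 | step 8 | 1-methyl 5-(2,2,2-trifluoroethyl) (5R,6S)-9,10-dichloro-6-[2-(ethylsulfanyl)-2-oxoethyl]-6-methyl-2-oxobicyclo[6.2.0]decane-1,5-dicarboxylate | O=C1CC[C@@H](C(=O)OCC(F)(F)F)[C@](C)(CC(=O)SCC)CC2C(Cl)C(Cl)C12C(=O)OC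
F4 | step 4 | (3Z)-2,4-bis[tert-butyl(dimethyl)silyloxy]penta-1,3-diene | C=C(O[Si](C)(C)C(C)(C)C)/C=C(\O[Si](C)(C)C(C)(C)C)C
F5 | step 4 | 2,2,2-trifluoroethyl (1R)-2,4-bis[tert-butyl(dimethyl)silyloxy]-2-methylcyclohex-3-ene-1-carboxylate | CC(C)(C)[Si](C)(C)OC1=CC(C)(O[Si](C)(C)C(C)(C)C)[C@H](C(=O)OCC(F)(F)F)CC1
A1 | direct plan | (4aR,5R,6R,8aR)-5-[2-(furan-3-yl)-2-oxoethyl]-5,8a-dimethyl-4a,5,6,7,8,8a-hexahydronaphthalene-1,6-dicarboxylic acid | C[C@@]12CC[C@@H](C(=O)O)[C@](C)(CC(=O)c3ccoc3)[C@H]1C=CC=C2C(=O)O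
A2 | direct plan | methyl (1R,2S)-3-ethenyl-2-{2-[methoxy(methyl)amino]-2-oxoethyl}-2,4-dimethylcyclohex-3-ene-1-carboxylate | C=CC1=C(C)CC[C@@H](C(=O)OC)[C@]1(C)CC(=O)N(C)OC
A3 | direct plan | (1R,2R,3E,5Z,7Z)-2-[2-(furan-3-yl)-2-oxoethyl]-2,8-dimethylcyclodeca-3,5,7-triene-1,7-dicarboxylic acid (ring geometry E,Z,E) | C/C1=C(C(=O)O)\C=C/C=C/[C@@](C)(CC(=O)c2ccoc2)[C@H](C(=O)O)CC1
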